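**Plan**

Numbering: O1–O2–C3(OH)(Me)–C4H(Me)–C5H2–C6(Me)(C1'H2–C2'H(Me)–(CH2)8Ph). The 1,2-dioxan-3-ol is the closed form of a γ-hydroperoxy ketone: C3 is a masked acetyl carbon and the peroxide carbon C6 stands γ to it, so the array C3(=O)–C4–C5–C6–O is what a peroxide leaves when it opens an acetylcyclopropane built from C4, C5 and C6.
Cuts, in order: C3–O2 (hemiketal); C6–O1, with C6 re-joined to C4 as a temporary cyclopropane bond; C4–C5 together with C5–C6 (removal of the C5 methylene from a C4=C6 tetrasubstituted allylic alcohol); C6–CH3 (enol tosylate coupling); C4–C6 (Claisen acylation of ethyl propanoate); the side-chain alkene (cross-metathesis).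
Forward: side chain from (R)-citronellic acid by cross-metathesis and hydrogenation; Claisen acylation; (E)-enol tosylate; stereoretentive methylation; reduction; cyclopropanation (the only carbocycle, a temporary one); oxidation and MeLi to the methyl ketone; H2O2 then opens the three-membered ring at C6 and the hydroperoxy ketone closes the dioxane.
Stereochemistry: C2' is bought with (R)-citronellic acid. C6 is set in the cyclopropanation (alkene geometry plus chiral boronate ligand) and inverted once in the peroxide opening. C3 (anomeric) and C4 (α to the masked ketone) are labile and are settled last by equilibration through the open chain, with the other C4 epimer separated and recycled.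

Key step: step 7

Remark: C3 and C4 are taken to interconvert through the open-chain hydroperoxy ketone, so they are fixed by equilibration and separation, not by a directed step; the bias at C4 is expected to be small.

**Route**

Step 1
Reactants: 1 (R)-citronellic acid [(3R)-3,7-dimethyloct-6-enoic acid]; 2 hex-5-en-1-ylbenzene (6-phenylhex-1-ene)
Product: 3 (3R)-3-methyl-11-phenylundec-6-enoic acid (E/Z mixture)
Conditions: second-generation Hoveyda–Grubbs catalyst [RuCl2(H2IMes)(=CH-C6H4-2-OiPr)] (5 mol%), 2 (3 equiv), CH2Cl2, 40 °C, argon sweep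
Reagents that add atoms: none
Why: Olefin cross-metathesis exchanges the isopropylidene terminus of the trisubstituted alkene in 1 for the terminal alkene of 2 (taken in excess), driven by loss of gaseous 2-methylpropene, and leaves the C3 stereocentre of 1 (the future C2') untouched.

Step 2
Reactants: 3 (3R)-3-methyl-11-phenylundec-6-enoic acid
Product: 4 (3R)-3-methyl-11-phenylundecanoic acid
Conditions: H2 (1 atm), Pd/C (10%), EtOAc, rt
Reagents that add atoms: none
Why: Heterogeneous hydrogenation saturates the disubstituted alkene, so both alkene isomers of 3 converge on one acid, while the arene, the carboxylic acid and the stereocentre are not affected.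

Step 3
Reactants: 4 (3R)-3-methyl-11-phenylundecanoic acid; 5 ethyl propanoate
Product: 7 ethyl (2RS,5R)-2,5-dimethyl-3-oxo-13-phenyltridecanoate, via acyl imidazolide 6 (not isolated)
Conditions: CDI, THF, rt; then LiCH(CH3)CO2Et (from 5 and LiN(iPr)2, THF, −78 °C; 2.2 equiv), −78 → −20 °C; AcOH quench
Reagents that add atoms: 1,1'-carbonyldiimidazole, O=C(n1ccnc1)n1ccnc1 (its imidazole unit is held only by 6; none of its atoms remains in 7)
Why: Claisen-type C-acylation of the lithium enolate of 5 by the acyl imidazolide gives the β-keto ester, the extra equivalent of enolate holding the product as its enolate until the quench; the new α-centre need not be controlled because it becomes trigonal in step 4.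

Step 4
Reactants: 7 ethyl (2RS,5R)-2,5-dimethyl-3-oxo-13-phenyltridecanoate
Product: 8 ethyl (2E,5R)-2,5-dimethyl-3-[(4-methylbenzenesulfonyl)oxy]-13-phenyltridec-2-enoate
Conditions: TsCl, N-methylimidazole, Et3N, CH2Cl2, 0 °C → rt
Reagents that add atoms: p-toluenesulfonyl chloride, Cc1ccc(cc1)S(Cl)(=O)=O
Why: O-Sulfonylation of the β-keto ester enolate under non-chelating amine conditions should place the sulfonate anti to the ester (the (E)-enol tosylate), fixing the alkene geometry that is later translated into the configuration at C6.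

Step 5
Reactants: 8 ethyl (2E,5R)-2,5-dimethyl-3-[(4-methylbenzenesulfonyl)oxy]-13-phenyltridec-2-enoate
Product: 9 ethyl (2Z,5R)-2,3,5-trimethyl-13-phenyltridec-2-enoate
Conditions: MeZnCl (2 equiv), PdCl2(dppf) (5 mol%), THF, 60 °C
Reagents that add atoms: methylzinc chloride, C[Zn]Cl
Why: Negishi cross-coupling (oxidative addition of zerovalent palladium into the activated C–OTs bond, transmetalation from zinc, reductive elimination) replaces the sulfonate by methyl with retention of alkene geometry, giving the tetrasubstituted (Z)-enoate.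

Step 6
Reactants: 9 ethyl (2Z,5R)-2,3,5-trimethyl-13-phenyltridec-2-enoate
Product: 10 (2Z,5R)-2,3,5-trimethyl-13-phenyltridec-2-en-1-ol
Conditions: iBu2AlH (2.5 equiv), CH2Cl2, −78 → 0 °C; aqueous work-up
Reagents that add atoms: none
Why: The aluminium hydride reduces the conjugated ester in 1,2-fashion to the allylic alcohol without touching the alkene geometry, providing the hydroxyl that anchors the cyclopropanation reagent.

Step 7
Reactants: 10 (2Z,5R)-2,3,5-trimethyl-13-phenyltridec-2-en-1-ol
Product: 11 [(1S,2R)-1,2-dimethyl-2-[(2R)-2-methyl-10-phenyldecyl]cyclopropyl]methanol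
Conditions: Zn(CH2I)2·DME (from Et2Zn, CH2I2, DME; 2.5 equiv), (4R,5R)-2-butyl-N,N,N',N'-tetramethyl-1,3,2-dioxaborolane-4,5-dicarboxamide (1.2 equiv), CH2Cl2, −10 °C → rt; aq. KOH work-up
Reagents that add atoms: diiodomethane, ICI
Why: The zinc alkoxide of 10 binds the chiral butylboronate, whose amide carbonyl chelates Zn(CH2I)2, and the carbenoid transfers CH2 (the future C5) to the C4=C6 alkene through a concerted butterfly transition state. The closest known reaction type is the dioxaborolane-controlled asymmetric Simmons–Smith cyclopropanation of allylic alcohols (Charette variant). The three-membered ring is closed by a concerted [2+1] methylene transfer in which the C4–C5 and C5–C6 bonds form together, so no exo/endo mode applies. The relative configuration of the two new quaternary centres follows stereospecifically from the (Z)-alkene (syn addition); the absolute sense comes from the (4R,5R)-ligand, which by its known facial preference with simple allylic alcohols should deliver CH2 to the face that gives the (1S,2R)-isomer, the one that places the C6 substituents correctly for the later invertive opening. The step needs π-face selectivity on a hindered tetrasubstituted alkene and chemoselectivity over the arene, and the allylic hydroxyl, which anchors both ligand and carbenoid, secures both.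

Step 8
Reactants: 11 [(1S,2R)-1,2-dimethyl-2-[(2R)-2-methyl-10-phenyldecyl]cyclopropyl]methanol
Product: 12 (1S,2R)-1,2-dimethyl-2-[(2R)-2-methyl-10-phenyldecyl]cyclopropane-1-carboxylic acid
Conditions: TEMPO (10 mol%), NaOCl (cat.), NaClO2 (2 equiv), MeCN, NaH2PO4/Na2HPO4 buffer pH 6.7, 35 °C
Reagents that add atoms: sodium chlorite, [Na+].[O-]Cl=O
Why: Nitroxyl/hypochlorite oxidation to the aldehyde with in situ chlorite (Pinnick-type) oxidation gives the acid under buffered conditions that spare the cyclopropane, the arene and both quaternary centres.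

Step 9
Reactants: 12 (1S,2R)-1,2-dimethyl-2-[(2R)-2-methyl-10-phenyldecyl]cyclopropane-1-carboxylic acid
Product: 14 1-[(1S,2R)-1,2-dimethyl-2-[(2R)-2-methyl-10-phenyldecyl]cyclopropyl]ethan-1-one, via dilithium gem-diolate 13 (not isolated)
Conditions: MeLi (3 equiv), Et2O, 0 °C → rt; inverse quench into ice water
Reagents that add atoms: methyllithium, [Li]C
Why: MeLi adds once to the lithium carboxylate and the resulting dilithium gem-diolate is inert to further addition, so the methyl ketone (the future C3 with its methyl group) appears only on hydrolysis; the fully substituted ring carbons cannot epimerise.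

Step 10
Reactants: 14 1-[(1S,2R)-1,2-dimethyl-2-[(2R)-2-methyl-10-phenyldecyl]cyclopropyl]ethan-1-one
Product: 16 (3S,4R,6S)-3,4,6-trimethyl-6-[(2R)-2-methyl-10-phenyldecyl]-1,2-dioxan-3-ol, via open-chain hydroperoxy ketone 15 (not isolated)
Conditions: anhydrous H2O2 in Et2O (10 equiv; caution), Sc(OTf)3 (10 mol%), Et2O, −20 → 0 °C; NaHCO3; SiO2 chromatography; other C4 epimer re-equilibrated (cat. camphorsulfonic acid, CH2Cl2, rt) and recycled
Reagents that add atoms: hydrogen peroxide, OO
Why: Proposed new method: coordination of Sc(OTf)3 to the acetyl oxygen polarises the doubly quaternary C4–C6 bond of the acylcyclopropane, H2O2 should attack C6 from the side opposite C4 in an SN2-like, strain-releasing homo-conjugate addition with inversion, and the enolate so released is protonated at C4 to give 15, whose hydroperoxide adds to the C3 carbonyl to close the dioxane; the closest known reaction types are the Lewis-acid-catalysed perhydrolysis of epoxides and oxetanes at a tertiary carbon with inversion, the acid-mediated homo-conjugate opening of acylcyclopropanes by halide, alcohol and carboxylate nucleophiles, and the stereoinvertive substitution at quaternary carbons of cyclopropylcarbinyl derivatives; C6 is thus relayed from the cyclopropane, C3 should take the axial-hydroxyl (anomeric) arrangement, and C4 is adjusted by equilibration through 15 towards the chair with equatorial C3-methyl, C4-methyl and C6 side chain.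

**Compound list**

1 | (R)-citronellic acid, (3R)-3,7-dimethyloct-6-enoic acid | C[C@H](CCC=C(C)C)CC(O)=O | starting material
2 | hex-5-en-1-ylbenzene (6-phenylhex-1-ene) | C=CCCCCc1ccccc1 | starting material
3 | (3R)-3-methyl-11-phenylundec-6-enoic acid (E/Z mixture) | C[C@H](CCC=CCCCCc1ccccc1)CC(O)=O | intermediate
4 | (3R)-3-methyl-11-phenylundecanoic acid | C[C@H](CCCCCCCCc1ccccc1)CC(O)=O | intermediate
5 | ethyl propanoate | CCC(=O)OCC | starting material
6 | 1-[(3R)-3-methyl-11-phenylundecanoyl]-1H-imidazole (acyl imidazolide) | C[C@H](CCCCCCCCc1ccccc1)CC(=O)n1ccnc1 | intermediate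
7 | ethyl (2RS,5R)-2,5-dimethyl-3-oxo-13-phenyltridecanoate | CCOC(=O)C(C)C(=O)C[C@H](C)CCCCCCCCc1ccccc1 | intermediate
8 | ethyl (2E,5R)-2,5-dimethyl-3-[(4-methylbenzenesulfonyl)oxy]-13-phenyltridec-2-enoate | CCOC(=O)/C(C)=C(/OS(=O)(=O)c1ccc(C)cc1)C[C@H](C)CCCCCCCCc1ccccc1 | intermediate
9 | ethyl (2Z,5R)-2,3,5-trimethyl-13-phenyltridec-2-enoate | CCOC(=O)/C(C)=C(/C)C[C@H](C)CCCCCCCCc1ccccc1 | intermediate
10 | (2Z,5R)-2,3,5-trimethyl-13-phenyltridec-2-en-1-ol | OC/C(C)=C(/C)C[C@H](C)CCCCCCCCc1ccccc1 | intermediate
11 | [(1S,2R)-1,2-dimethyl-2-[(2R)-2-methyl-10-phenyldecyl]cyclopropyl]methanol | OC[C@@]1(C)C[C@@]1(C)C[C@H](C)CCCCCCCCc1ccccc1 | intermediate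
12 | (1S,2R)-1,2-dimethyl-2-[(2R)-2-methyl-10-phenyldecyl]cyclopropane-1-carboxylic acid | OC(=O)[C@@]1(C)C[C@@]1(C)C[C@H](C)CCCCCCCCc1ccccc1 | intermediate
13 | dilithium 1-[(1S,2R)-1,2-dimethyl-2-[(2R)-2-methyl-10-phenyldecyl]cyclopropyl]ethane-1,1-bis(olate) | [Li+].[Li+].CC([O-])([O-])[C@@]1(C)C[C@@]1(C)C[C@H](C)CCCCCCCCc1ccccc1 | intermediate
14 | 1-[(1S,2R)-1,2-dimethyl-2-[(2R)-2-methyl-10-phenyldecyl]cyclopropyl]ethan-1-one | CC(=O)[C@@]1(C)C[C@@]1(C)C[C@H](C)CCCCCCCCc1ccccc1 | intermediate
15 | (3RS,5S,7R)-5-hydroperoxy-3,5,7-trimethyl-15-phenylpentadecan-2-one | CC(=O)C(C)C[C@@](C)(OO)C[C@H](C)CCCCCCCCc1ccccc1 | intermediate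
16 | (3S,4R,6S)-3,4,6-trimethyl-6-[(2R)-2-methyl-10-phenyldecyl]-1,2-dioxan-3-ol | C[C@H](CCCCCCCCc1ccccc1)C[C@@]1(C)C[C@@H](C)[C@@](C)(O)OO1 | target

Total step count: 10. Longest linear sequence: 10 steps (1 to 16).

**Steps most likely to fail**

Step 10 (proposed new method). The peroxide may add to the activated carbonyl and trigger Baeyer–Villiger migration instead of attacking the ring. The quaternary ring carbon may ionise before the nucleophile arrives, or the tertiary peroxide may re-ionise afterwards, eroding the configuration at C6. The acylcyclopropane may ring-expand to a dihydrofuran (Cloke–Wilson) or eliminate. The equilibration may discriminate only weakly between the C4 epimers, so that repeated separation and recycling is needed. The fallback uses known chemistry and gives up the control at C6. Starting from 14, ring opening with Me3SiI (from Me3SiCl and NaI, MeCN) and aqueous work-up would give the tertiary iodide (7R)-5-iodo-3,5,7-trimethyl-15-phenylpentadecan-2-one F1. Elimination with DBU would give the γ,δ-unsaturated ketone (7R)-3,7-dimethyl-5-methylidene-15-phenylpentadecan-2-one F2, together with non-conjugated double-bond isomers that behave alike. Mukaiyama–Isayama peroxidation (Co(acac)2, O2, Et3SiH, 1,2-dichloroethane) would place the silyl peroxide at the tertiary carbon to give (7R)-3,5,7-trimethyl-15-phenyl-5-[(triethylsilyl)peroxy]pentadecan-2-one F3. Desilylation (aq. HCl, MeOH) would release the hydroperoxy ketone and return to the route at 16, now as both C6 epimers, which would have to be separated by preparative HPLC.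

Step 7. Methylene transfer to the hindered tetrasubstituted alkene may be sluggish, or π-face discrimination by the ligand incomplete, which would lower the purity at C6. The fallback replaces reagent control by substrate control. From 9, MeNHOMe·HCl and iPrMgCl would give the Weinreb amide (2Z,5R)-N-methoxy-N,2,3,5-tetramethyl-13-phenyltridec-2-enamide F4, and MeMgBr would give the enone (3Z,6R)-3,4,6-trimethyl-14-phenyltetradec-3-en-2-one F5. Corey–Bakshi–Shibata reduction with the (R)-oxazaborolidine and BH3·SMe2 would give the allylic alcohol (2S,3Z,6R)-3,4,6-trimethyl-14-phenyltetradec-3-en-2-ol F6. Hydroxyl-directed Simmons–Smith cyclopropanation (Et2Zn, CH2I2), in which allylic 1,3-strain should hold the carbinol hydrogen in the alkene plane and the zinc alkoxide deliver CH2 to its own face, would give (1S)-1-[(1S,2R)-1,2-dimethyl-2-[(2R)-2-methyl-10-phenyldecyl]cyclopropyl]ethan-1-ol F7. Dess–Martin oxidation would rejoin the route at 14.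

Step 4. Geometric control in the enol sulfonylation may be incomplete, or the enol tosylate may isomerise; either would be carried through steps 5 to 7 into the wrong configuration at C6. The fallback uses the complementary geometric series with the enantiomeric ligand. From 7, chelation-controlled sulfonylation (TsCl, TMEDA, LiCl) would give ethyl (2Z,5R)-2,5-dimethyl-3-[(4-methylbenzenesulfonyl)oxy]-13-phenyltridec-2-enoate F8. The operations of steps 5 and 6 would give ethyl (2E,5R)-2,3,5-trimethyl-13-phenyltridec-2-enoate F9 and (2E,5R)-2,3,5-trimethyl-13-phenyltridec-2-en-1-ol F10. Cyclopropanation as in step 7, but with the (4S,5S)-dioxaborolane, would give [(1R,2R)-1,2-dimethyl-2-[(2R)-2-methyl-10-phenyldecyl]cyclopropyl]methanol F11, which has the same configuration at the future C6 and the opposite one at the future C4. The operations of steps 8 and 9 would give (1R,2R)-1,2-dimethyl-2-[(2R)-2-methyl-10-phenyldecyl]cyclopropane-1-carboxylic acid F12 and, through dilithium 1-[(1R,2R)-1,2-dimethyl-2-[(2R)-2-methyl-10-phenyldecyl]cyclopropyl]ethane-1,1-bis(olate) F13, the ketone 1-[(1R,2R)-1,2-dimethyl-2-[(2R)-2-methyl-10-phenyldecyl]cyclopropyl]ethan-1-one F14. Because the future C4 becomes trigonal in step 10, F14 converges on 15 under the conditions of step 10, and the route is rejoined there.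

Further compounds
F1 | step 10 | (7R)-5-iodo-3,5,7-trimethyl-15-phenylpentadecan-2-one | CC(=O)C(C)CC(C)(I)C[C@H](C)CCCCCCCCc1ccccc1
F2 | step 10 | (7R)-3,7-dimethyl-5-methylidene-15-phenylpentadecan-2-one | CC(=O)C(C)CC(=C)C[C@H](C)CCCCCCCCc1ccccc1
F3 | step 10 | (7R)-3,5,7-trimethyl-15-phenyl-5-[(triethylsilyl)peroxy]pentadecan-2-one | CC(=O)C(C)CC(C)(OO[Si](CC)(CC)CC)C[C@H](C)CCCCCCCCc1ccccc1
F4 | step 7 | (2Z,5R)-N-methoxy-N,2,3,5-tetramethyl-13-phenyltridec-2-enamide | CON(C)C(=O)/C(C)=C(/C)C[C@H](C)CCCCCCCCc1ccccc1
F5 | step 7 | (3Z,6R)-3,4,6-trimethyl-14-phenyltetradec-3-en-2-one | CC(=O)/C(C)=C(/C)C[C@H](C)CCCCCCCCc1ccccc1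
F6 | step 7 | (2S,3Z,6R)-3,4,6-trimethyl-14-phenyltetradec-3-en-2-ol | C[C@H](O)/C(C)=C(/C)C[C@H](C)CCCCCCCCc1ccccc1
F7 | step 7 | (1S)-1-[(1S,2R)-1,2-dimethyl-2-[(2R)-2-methyl-10-phenyldecyl]cyclopropyl]ethan-1-ol | C[C@H](O)[C@@]1(C)C[C@@]1(C)C[C@H](C)CCCCCCCCc1ccccc1
F8 | step 4 | ethyl (2Z,5R)-2,5-dimethyl-3-[(4-methylbenzenesulfonyl)oxy]-13-phenyltridec-2-enoate | CCOC(=O)/C(C)=C(\OS(=O)(=O)c1ccc(C)cc1)C[C@H](C)CCCCCCCCc1ccccc1
F9 | step 4 | ethyl (2E,5R)-2,3,5-trimethyl-13-phenyltridec-2-enoate | CCOC(=O)/C(C)=C(\C)C[C@H](C)CCCCCCCCc1ccccc1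
F10 | step 4 | (2E,5R)-2,3,5-trimethyl-13-phenyltridec-2-en-1-ol | OC/C(C)=C(\C)C[C@H](C)CCCCCCCCc1ccccc1
F11 | step 4 | [(1R,2R)-1,2-dimethyl-2-[(2R)-2-methyl-10-phenyldecyl]cyclopropyl]methanol | OC[C@]1(C)C[C@@]1(C)C[C@H](C)CCCCCCCCc1ccccc1
F12 | step 4 | (1R,2R)-1,2-dimethyl-2-[(2R)-2-methyl-10-phenyldecyl]cyclopropane-1-carboxylic acid | OC(=O)[C@]1(C)C[C@@]1(C)C[C@H](C)CCCCCCCCc1ccccc1
F13 | step 4 | dilithium 1-[(1R,2R)-1,2-dimethyl-2-[(2R)-2-methyl-10-phenyldecyl]cyclopropyl]ethane-1,1-bis(olate) | [Li+].[Li+].CC([O-])([O-])[C@]1(C)C[C@@]1(C)C[C@H](C)CCCCCCCCc1ccccc1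
F14 | step 4 | 1-[(1R,2R)-1,2-dimethyl-2-[(2R)-2-methyl-10-phenyldecyl]cyclopropyl]ethan-1-one | CC(=O)[C@]1(C)C[C@@]1(C)C[C@H](C)CCCCCCCCc1ccccc1
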